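**Retrosynthetic overview**

1. Feature: in the 6-oxabicyclo[3.2.1]octane-7,8-dione core the lactone ring (C1–C7–O6–C5–C8) is a tetronic acid in disguise. The C8 ketone lies between C1 (also α to the C7 lactone carbonyl) and C5 (also α to the side-chain ketone and bound to O6). Both carbons are nucleophilic, so the C2–C3–C4 bridge can be laid across them as a three-carbon bis-electrophile.
2. C3 prenyl ⇒ C3 formyl group (vinyl addition, acetylation, reductive allylic transposition, cross-metathesis).
3. Key disconnection: C1–C2 (allylic alkylation) and C5–C4 (Michael addition) ⇒ 3-prenyl-5-[(R)-2-methylbutanoyl]tetronic acid + 2-(acetoxymethyl)-3-methylbut-2-enal.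
4. Tetronic acid ⇒ 4-methoxyfuran-2(5H)-one (C3 bromination/Stille prenylation, C5 aldol with (R)-2-methylbutanal, oxidation, O-demethylation); enal ⇒ diethyl isopropylidenemalonate.
5. Ring order: the five-membered lactone ring is bought; the six-membered carbocycle (C1–C2–C3–C4–C5–C8) is the only ring made, in the key step.

Key step: step 11

Remark (numbering): core atoms are numbered as in 6-oxabicyclo[3.2.1]octane: C1 prenylated bridgehead, C2 CH2, C3 CH, C4 CMe2, C5 bridgehead bearing O6 and the acyl group, C7 lactone carbonyl, C8 bridging ketone.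
Remark (ligand): the enantiomer of the ligand in step 11 is chosen to deliver the (1S) bridgehead; one calibration run settles the choice.
Remark (tautomers): the tetronic acid and the monocyclic key-step intermediate are drawn as chelated enols; the aldol adduct and its ketone are mixtures at centres that are erased later.

**Step 1**
Reactants: 1 4-methoxyfuran-2(5H)-one
Product: 2 3-bromo-4-methoxyfuran-2(5H)-one
Conditions: NBS, MeCN, rt, dark
Reagents that add atoms: N-bromosuccinimide, O=C1CCC(=O)N1Br
Why: Electrophilic bromination of the push–pull enol ether at its nucleophilic C3 (addition–elimination), with the polar solvent and exclusion of light holding back radical bromination at C5.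

**Step 2**
Reactants: 2 3-bromo-4-methoxyfuran-2(5H)-one
Product: 3 4-methoxy-3-(3-methylbut-2-en-1-yl)furan-2(5H)-one
Conditions: Bu3SnCH2CH=CMe2, Pd(PPh3)4 (5 mol %), CuI (10 mol %), DMF, 80 °C
Reagents that add atoms: tributyl(3-methylbut-2-en-1-yl)stannane, CCCC[Sn](CCCC)(CCCC)CC=C(C)C
Why: Stille cross-coupling of the vinylic bromide with the allylic stannane, where reductive elimination at the less substituted allyl terminus should give the linear prenyl group and avoid the O- and bis-alkylation that direct prenylation of tetronic acid suffers.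

**Step 3**
Reactants: 4 (R)-2-methylbutanoic acid
Product: 5 (R)-2-methylbutan-1-ol
Conditions: LiAlH4, Et2O, 0 °C → rt
Reagents that add atoms: none
Why: Hydride reduction of the carboxylic acid, in which the carboxylate stage is not enolised and the stereocentre is carried through unchanged.

**Step 4**
Reactants: 5 (R)-2-methylbutan-1-ol
Product: 6 (R)-2-methylbutanal
Conditions: TEMPO (1 mol %), KBr (10 mol %), aq NaOCl, NaHCO3, CH2Cl2/H2O, 0 °C
Reagents that add atoms: none
Why: Nitroxyl-catalysed hypochlorite oxidation (Anelli oxidation) is fast at 0 °C under buffered conditions and should give the α-branched aldehyde without racemisation, for immediate use.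

**Step 5**
Reactants: 3 4-methoxy-3-(3-methylbut-2-en-1-yl)furan-2(5H)-one; 6 (R)-2-methylbutanal
Product: 8 5-[(2R)-1-hydroxy-2-methylbutyl]-4-methoxy-3-(3-methylbut-2-en-1-yl)furan-2(5H)-one (mixture at C5 and the carbinol carbon), via lithium furan-2-olate 7 (not isolated)
Conditions: LiN(i-Pr)2, THF, −78 °C; then 6, −78 °C; AcOH quench at −78 °C
Reagents that add atoms: none
Why: γ-Deprotonation of the methyl tetronate gives the aromatic 2-furanolate, which undergoes a vinylogous aldol addition through C5 faster than it enolises the aldehyde; the two new centres are unselective, but one is oxidised in step 6 and the other becomes quaternary in step 11.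

**Step 6**
Reactants: 8 5-[(2R)-1-hydroxy-2-methylbutyl]-4-methoxy-3-(3-methylbut-2-en-1-yl)furan-2(5H)-one
Product: 9 4-methoxy-5-[(2R)-2-methylbutanoyl]-3-(3-methylbut-2-en-1-yl)furan-2(5H)-one (C5 epimers in equilibrium with the enol)
Conditions: Dess–Martin periodinane (1.2 equiv), NaHCO3, CH2Cl2, 0 °C → rt
Reagents that add atoms: none
Why: Dess–Martin oxidation of the secondary alcohol under buffered, non-basic conditions, in which the product enolises towards C5 and not towards the side-chain stereocentre, which therefore keeps its configuration.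

**Step 7**
Reactants: 9 4-methoxy-5-[(2R)-2-methylbutanoyl]-3-(3-methylbut-2-en-1-yl)furan-2(5H)-one
Product: 10 4-hydroxy-5-[(2R)-2-methylbutanoyl]-3-(3-methylbut-2-en-1-yl)furan-2(5H)-one (chelated dienol tautomer drawn)
Conditions: LiCl, DMSO, 60 °C; then 1 M HCl work-up; used at once under argon
Reagents that add atoms: none
Why: SN2 demethylation of the vinylogous methyl ester by chloride, in which the acyl-substituted tetronate is a good leaving group, under neutral conditions that spare the prenyl group and the side-chain stereocentre.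

**Step 8**
Reactants: 11 diethyl 2-(propan-2-ylidene)propanedioate (diethyl isopropylidenemalonate)
Product: 12 2-(propan-2-ylidene)propane-1,3-diol
Conditions: i-Bu2AlH (4.5 equiv), CH2Cl2, −78 → 0 °C; aq potassium sodium tartrate
Reagents that add atoms: none
Why: 1,2-Reduction of both ester groups by the aluminium hydride, in which the fully substituted β-carbon of the alkylidene malonate resists conjugate hydride addition.

**Step 9**
Reactants: 12 2-(propan-2-ylidene)propane-1,3-diol
Product: 14 2-(hydroxymethyl)-3-methylbut-2-en-1-yl acetate, via cyclic orthoester 13 (not isolated)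
Conditions: MeC(OMe)3, PPTS (cat.), CH2Cl2, rt; then H2O, rt
Reagents that add atoms: trimethyl orthoacetate, CC(OC)(OC)OC; water, O
Why: Mono-acylation of a symmetrical 1,3-diol through its cyclic orthoester, whose mild acid hydrolysis opens the ring to exactly one acetate and one free hydroxyl group.

**Step 10**
Reactants: 14 2-(hydroxymethyl)-3-methylbut-2-en-1-yl acetate
Product: 15 2-(acetoxymethyl)-3-methylbut-2-enal
Conditions: Dess–Martin periodinane, NaHCO3, CH2Cl2, 0 °C → rt
Reagents that add atoms: none
Why: Dess–Martin oxidation of the primary allylic alcohol to the enal, under conditions that leave the allylic acetate in place.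

**Step 11**
Reactants: 10 4-hydroxy-5-[(2R)-2-methylbutanoyl]-3-(3-methylbut-2-en-1-yl)furan-2(5H)-one; 15 2-(acetoxymethyl)-3-methylbut-2-enal
Product: 17 (1S,3S,5S)-4,4-dimethyl-5-[(2R)-2-methylbutanoyl]-1-(3-methylbut-2-en-1-yl)-7,8-dioxo-6-oxabicyclo[3.2.1]octane-3-carbaldehyde, via C-allylated furandione 16 (not isolated)
Conditions: Pd2(dba)3·CHCl3 (2.5 mol %), trans-N,N'-(cyclohexane-1,2-diyl)bis[2-(diphenylphosphino)benzamide] (7.5 mol %, whichever enantiomer gives (3S)-16), Et3N (1.1 equiv), 15 (1.0 equiv, slow addition), degassed CH2Cl2, 0 °C → rt; then DBU (1.5 equiv), rt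
Reagents that add atoms: none
Why: Zerovalent palladium ionises the primary allylic acetate of 15 to a 2-formyl-1,1-dimethyl-π-allyl complex, and the triethylammonium tetronate of 10 attacks its CH2 terminus through the prenyl-bearing carbon (Tsuji–Trost allylic alkylation; an O-allylated tetronate would re-ionise and drain to the C-allyl isomer) to give 16 with the C1–C2 bond. DBU then removes the diketone C–H of 16 and the enolate adds to the β,β-dimethyl enal in an intramolecular Michael addition, a 6-endo-trig closure that forms C5–C4 and the cyclohexanone ring; the closest known reaction type is the alkylative α,α′-annulation of cyclic 1,3-dicarbonyl compounds with 2-(acetoxymethyl) enals. C1 is set by the chiral ligand, which tells apart the two faces of the flat tetronate (the distant side-chain centre gives no bias); C5 follows from C1 because the three-carbon bridge can only reach the face of the lactone ring from which it hangs; C3 is set thermodynamically, DBU epimerising the aldehyde α-carbon to the equatorial position that points away from the lactone bridge. The step needs attack through the prenyl-bearing and not the acyl-bearing carbon, which the charge distribution of the mono-anion (a tetronate whose acyl-bearing carbon stays protonated or enolised) and the shielding by the branched acyl group should secure, and attack at the CH2 and not the CMe2 allyl terminus, which sterics and the conjugated enal product favour. It also needs 1,4- over 1,2-addition in the closure, which the reversibility of the aldol mode under DBU provides, and it is helped by the absence of any acidic hydrogen at the bridgeheads of 17.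

**Step 12**
Reactants: 17 (1S,3S,5S)-4,4-dimethyl-5-[(2R)-2-methylbutanoyl]-1-(3-methylbut-2-en-1-yl)-7,8-dioxo-6-oxabicyclo[3.2.1]octane-3-carbaldehyde
Product: 18 (1S,3S,5S)-3-(1-hydroxyprop-2-en-1-yl)-4,4-dimethyl-5-[(2R)-2-methylbutanoyl]-1-(3-methylbut-2-en-1-yl)-6-oxabicyclo[3.2.1]octane-7,8-dione (carbinol epimers)
Conditions: CH2=CHMgBr (1.1 equiv), THF, −78 °C; aq NH4Cl
Reagents that add atoms: vinylmagnesium bromide, C=C[Mg]Br
Why: Grignard addition at −78 °C to the aldehyde, the most electrophilic of the four carbonyl groups (each ketone is flanked by a quaternary carbon and the lactone is α-quaternary); the carbinol centre is not controlled and is erased in step 14.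

**Step 13**
Reactants: 18 (1S,3S,5S)-3-(1-hydroxyprop-2-en-1-yl)-4,4-dimethyl-5-[(2R)-2-methylbutanoyl]-1-(3-methylbut-2-en-1-yl)-6-oxabicyclo[3.2.1]octane-7,8-dione
Product: 19 1-[(1S,3S,5S)-4,4-dimethyl-5-[(2R)-2-methylbutanoyl]-1-(3-methylbut-2-en-1-yl)-7,8-dioxo-6-oxabicyclo[3.2.1]octan-3-yl]prop-2-en-1-yl acetate (carbinol epimers)
Conditions: Ac2O, DMAP (cat.), pyridine, CH2Cl2, rt
Reagents that add atoms: acetic anhydride, CC(=O)OC(C)=O
Why: DMAP-catalysed acetylation of the secondary allylic alcohol under mild conditions that do not enolise the side-chain ketone.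

**Step 14**
Reactants: 19 1-[(1S,3S,5S)-4,4-dimethyl-5-[(2R)-2-methylbutanoyl]-1-(3-methylbut-2-en-1-yl)-7,8-dioxo-6-oxabicyclo[3.2.1]octan-3-yl]prop-2-en-1-yl acetate
Product: 20 (1S,3S,5S)-4,4-dimethyl-5-[(2R)-2-methylbutanoyl]-1-(3-methylbut-2-en-1-yl)-3-(prop-2-en-1-yl)-6-oxabicyclo[3.2.1]octane-7,8-dione
Conditions: Pd2(dba)3·CHCl3 (2.5 mol %), n-Bu3P (10 mol %), HCO2H, Et3N, THF, 60 °C
Reagents that add atoms: none
Why: Palladium-catalysed formate reduction of the allylic acetate (Tsuji reductive transposition), in which zerovalent palladium ionises the acetate and the palladium formate delivers hydride to the more substituted allyl terminus with loss of CO2, so both carbinol epimers should converge on the terminal alkene; triethylammonium formate is used because it carries no nucleophilic amine that could open the β-keto lactone.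

**Step 15**
Reactants: 20 (1S,3S,5S)-4,4-dimethyl-5-[(2R)-2-methylbutanoyl]-1-(3-methylbut-2-en-1-yl)-3-(prop-2-en-1-yl)-6-oxabicyclo[3.2.1]octane-7,8-dione
Product: 21 (1S,3S,5S)-4,4-dimethyl-5-[(2R)-2-methylbutanoyl]-1,3-bis(3-methylbut-2-en-1-yl)-6-oxabicyclo[3.2.1]octane-7,8-dione
Conditions: second-generation Grubbs catalyst (5 mol %), 2-methylbut-2-ene/CH2Cl2, 40 °C
Reagents that add atoms: 2-methylbut-2-ene, CC=C(C)C
Why: Olefin cross-metathesis with a large excess of 2-methylbut-2-ene turns the terminal alkene into the prenyl group, while the prenyl group at C1 only exchanges degenerately and the locked diequatorial placement of the two side chains rules out ring closure between them.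

**Compound list**

1 | 4-methoxyfuran-2(5H)-one | COC1=CC(=O)OC1 | starting material
2 | 3-bromo-4-methoxyfuran-2(5H)-one | COC1=C(Br)C(=O)OC1 | intermediate
3 | 4-methoxy-3-(3-methylbut-2-en-1-yl)furan-2(5H)-one | COC1=C(CC=C(C)C)C(=O)OC1 | intermediate
4 | (R)-2-methylbutanoic acid | CC[C@@H](C)C(=O)O | starting material
5 | (R)-2-methylbutan-1-ol | CC[C@@H](C)CO | intermediate
6 | (R)-2-methylbutanal | CC[C@@H](C)C=O | intermediate
7 | lithium 4-methoxy-3-(3-methylbut-2-en-1-yl)furan-2-olate | [Li+].[O-]C1=C(CC=C(C)C)C(OC)=CO1 | intermediate (not isolated)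
8 | 5-[(2R)-1-hydroxy-2-methylbutyl]-4-methoxy-3-(3-methylbut-2-en-1-yl)furan-2(5H)-one | CC[C@@H](C)C(O)C1OC(=O)C(CC=C(C)C)=C1OC | intermediate
9 | 4-methoxy-5-[(2R)-2-methylbutanoyl]-3-(3-methylbut-2-en-1-yl)furan-2(5H)-one | CC[C@@H](C)C(=O)C1OC(=O)C(CC=C(C)C)=C1OC | intermediate
10 | 4-hydroxy-5-[(2R)-2-methylbutanoyl]-3-(3-methylbut-2-en-1-yl)furan-2(5H)-one (dienol tautomer) | CC[C@@H](C)/C(O)=C1\OC(=O)C(CC=C(C)C)=C1O | intermediate
11 | diethyl 2-(propan-2-ylidene)propanedioate | CCOC(=O)C(=C(C)C)C(=O)OCC | starting material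
12 | 2-(propan-2-ylidene)propane-1,3-diol | CC(C)=C(CO)CO | intermediate
13 | 2-methoxy-2-methyl-5-(propan-2-ylidene)-1,3-dioxane | COC1(C)OCC(=C(C)C)CO1 | intermediate (not isolated)
14 | 2-(hydroxymethyl)-3-methylbut-2-en-1-yl acetate | CC(C)=C(CO)COC(C)=O | intermediate
15 | 2-(acetoxymethyl)-3-methylbut-2-enal | CC(C)=C(COC(C)=O)C=O | intermediate
16 | (3S)-3-(2-formyl-3-methylbut-2-en-1-yl)-5-[(2R)-2-methylbutanoyl]-3-(3-methylbut-2-en-1-yl)furan-2,4(3H,5H)-dione (chelated enol of the side-chain ketone) | CC[C@@H](C)/C(O)=C1\OC(=O)[C@@](CC=C(C)C)(CC(C=O)=C(C)C)C1=O | intermediate (not isolated)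
17 | (1S,3S,5S)-4,4-dimethyl-5-[(2R)-2-methylbutanoyl]-1-(3-methylbut-2-en-1-yl)-7,8-dioxo-6-oxabicyclo[3.2.1]octane-3-carbaldehyde | CC[C@@H](C)C(=O)[C@@]12OC(=O)[C@@](CC=C(C)C)(C[C@H](C=O)C1(C)C)C2=O | intermediate
18 | (1S,3S,5S)-3-(1-hydroxyprop-2-en-1-yl)-4,4-dimethyl-5-[(2R)-2-methylbutanoyl]-1-(3-methylbut-2-en-1-yl)-6-oxabicyclo[3.2.1]octane-7,8-dione | CC[C@@H](C)C(=O)[C@@]12OC(=O)[C@@](CC=C(C)C)(C[C@H](C(O)C=C)C1(C)C)C2=O | intermediate
19 | 1-[(1S,3S,5S)-4,4-dimethyl-5-[(2R)-2-methylbutanoyl]-1-(3-methylbut-2-en-1-yl)-7,8-dioxo-6-oxabicyclo[3.2.1]octan-3-yl]prop-2-en-1-yl acetate | CC[C@@H](C)C(=O)[C@@]12OC(=O)[C@@](CC=C(C)C)(C[C@H](C(OC(C)=O)C=C)C1(C)C)C2=O | intermediate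
20 | (1S,3S,5S)-4,4-dimethyl-5-[(2R)-2-methylbutanoyl]-1-(3-methylbut-2-en-1-yl)-3-(prop-2-en-1-yl)-6-oxabicyclo[3.2.1]octane-7,8-dione | CC[C@@H](C)C(=O)[C@@]12OC(=O)[C@@](CC=C(C)C)(C[C@H](CC=C)C1(C)C)C2=O | intermediate
21 | (1S,3S,5S)-4,4-dimethyl-5-[(2R)-2-methylbutanoyl]-1,3-bis(3-methylbut-2-en-1-yl)-6-oxabicyclo[3.2.1]octane-7,8-dione | CC[C@@H](C)C(=O)[C@@]12OC(=O)[C@@](CC=C(C)C)(C[C@H](CC=C(C)C)C1(C)C)C2=O | target

**Step count**

Total: 15 steps. Longest linear sequence: 10 steps (1, 2, 5, 6, 7, 11, 12, 13, 14, 15).

**Steps most likely to fail**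

Step 11. What may go wrong: loss of site selectivity in the allylation (attack of the ambident anion through the acyl-bearing carbon, or a second allylation at the diketone stage before it cyclises), so that the annulation gives the wrong connectivity. Fallback: the side chain is kept at the alcohol oxidation level while the quaternary centre is made, so that the tetronate has only one nucleophilic carbon, and allylation, oxidation and ring closure become separate operations. It sets out from 8. Demethylation with LiCl in DMSO should give 4-hydroxy-5-[(2R)-1-hydroxy-2-methylbutyl]-3-(3-methylbut-2-en-1-yl)furan-2(5H)-one F1. Allylic alkylation of F1 with 15 under the palladium/ligand system of step 11 (the appropriate ligand enantiomer, Et3N, CH2Cl2, no DBU) should give (3S)-3-(2-formyl-3-methylbut-2-en-1-yl)-5-[(2R)-1-hydroxy-2-methylbutyl]-3-(3-methylbut-2-en-1-yl)furan-2,4(3H,5H)-dione F2. Dess–Martin oxidation of F2 gives 16, now isolated, where the fallback comes back to the route; DBU in CH2Cl2 then closes 16 to 17.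

Step 12. What may go wrong: poor chemoselectivity of the hard organomagnesium reagent (addition to the C8 or side-chain ketone), or deprotonation at C3 followed by retro-Michael opening of the carbocycle. Fallback: one-carbon homologation with phosphorus ylides, which discriminate more strongly in favour of the aldehyde. It sets out from 17. Wittig reaction with Ph3P=CHOMe (from (methoxymethyl)triphenylphosphonium chloride and KN(SiMe3)2, THF, −78 → 0 °C) should give the methyl enol ether (1S,3R,5S)-3-(2-methoxyethenyl)-4,4-dimethyl-5-[(2R)-2-methylbutanoyl]-1-(3-methylbut-2-en-1-yl)-6-oxabicyclo[3.2.1]octane-7,8-dione F3. Hydrolysis with dilute HCl in THF should give the homologous aldehyde 2-[(1S,3R,5S)-4,4-dimethyl-5-[(2R)-2-methylbutanoyl]-1-(3-methylbut-2-en-1-yl)-7,8-dioxo-6-oxabicyclo[3.2.1]octan-3-yl]acetaldehyde F4. Wittig reaction of F4 with Ph3P=CMe2 (from isopropyltriphenylphosphonium iodide and n-BuLi, THF, −78 → 0 °C) gives 21, where the fallback comes back to the route and bypasses 18, 19 and 20.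

Step 2. What may go wrong: allylic transposition during transmetalation or reductive elimination, giving the 1,1-dimethylallyl isomer beside or instead of the prenyl compound. Fallback: a symmetrical allyl group is coupled first and the gem-dimethyl terminus is added by metathesis. It sets out from 2. Stille coupling with allyltributylstannane (Pd(PPh3)4, DMF, 80 °C) should give 4-methoxy-3-(prop-2-en-1-yl)furan-2(5H)-one F5. Cross-metathesis of F5 with 2-methylbut-2-ene (second-generation Grubbs catalyst, CH2Cl2, 40 °C) gives 3, where the fallback comes back to the route.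

**Further compounds**

F1 | step 11 | 4-hydroxy-5-[(2R)-1-hydroxy-2-methylbutyl]-3-(3-methylbut-2-en-1-yl)furan-2(5H)-one | CC[C@@H](C)C(O)C1OC(=O)C(CC=C(C)C)=C1O
F2 | step 11 | (3S)-3-(2-formyl-3-methylbut-2-en-1-yl)-5-[(2R)-1-hydroxy-2-methylbutyl]-3-(3-methylbut-2-en-1-yl)furan-2,4(3H,5H)-dione | CC[C@@H](C)C(O)C1OC(=O)[C@@](CC=C(C)C)(CC(C=O)=C(C)C)C1=O
F3 | step 12 | (1S,3R,5S)-3-(2-methoxyethenyl)-4,4-dimethyl-5-[(2R)-2-methylbutanoyl]-1-(3-methylbut-2-en-1-yl)-6-oxabicyclo[3.2.1]octane-7,8-dione | CC[C@@H](C)C(=O)[C@@]12OC(=O)[C@@](CC=C(C)C)(C[C@H](C=COC)C1(C)C)C2=O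
F4 | step 12 | 2-[(1S,3R,5S)-4,4-dimethyl-5-[(2R)-2-methylbutanoyl]-1-(3-methylbut-2-en-1-yl)-7,8-dioxo-6-oxabicyclo[3.2.1]octan-3-yl]acetaldehyde | CC[C@@H](C)C(=O)[C@@]12OC(=O)[C@@](CC=C(C)C)(C[C@H](CC=O)C1(C)C)C2=O
F5 | step 2 | 4-methoxy-3-(prop-2-en-1-yl)furan-2(5H)-one | COC1=C(CC=C)C(=O)OC1
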